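The runs were computed from invented constants; scatter was added.

25.9% of the substrate charged was where the other capture product stood in the last two readings of this flask, 26.1% and 25.7%, a difference of 0.4 percentage points against a scatter of 0.5 points.

| setting | summer | flask |
|---|---|---|
| substrate | 0.96 M | 0.96 M |
| first nucleophile | 1.01 M | 1.01 M |
| second nucleophile | 1.92 M | 1.92 M |
| remark | the very flask that is asked about, followed so far |  |
| time |  | 15 d |

- summer (time / d: target / %, other capture product / %): 0.208: 3.6, 11.3; 0.417: 7.6, 18.6; 0.833: 14.1, 23.3; 1.25: 23.8, 26.1; 2.50: 37.7, 25.7

(each reading ± 0.5 percentage points)

* share of target in target plus other capture product at 1.0 h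
* share of target in target plus other capture product at 20 h
* share of target in target plus other capture product at 15 d
* which of target and other capture product there is more of at 15 d

- a reading or a percentage of target counts all its forms, free or not

I froze that level, assuming kinetic control to the end, and carried it as the capture yield 12.9%, the part of the second nucleophile's charge read as other capture product. If the whole remainder became target, the share had this ceiling:

ceiling = 1 − capture yield × second nucleophile charge / substrate charge = 74.1%

For the floor, target stuck at 37.7% gave 59.3%. To tighten it by an estimate that carries the scatter of the readings, I read a pseudo-first-order constant from the fall of the remainder over the last interval, then scaled it by the first nucleophile left at the ceiling against that in the interval: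

0.251 d⁻¹ × 0.299 M / 0.715 M = 0.105 d⁻¹

estimated remainder at 15 d = 9.86%, so estimated floor = 71.3%

The forecast gave 20.5%, 38.5% and 88%, with target ahead, holding that “the target keeps draining the substrate and other-product pool”. Its last share stood higher than my ceiling.

The flask gave 21.1%, 39.4% and 72.5%, inside my bracket, with target ahead at 70.2% against 26.6%.

    substrate ⇌ intermediate (K = 0.00510, k = 1.39 × 10⁻⁵ s⁻¹)
    first nucleophile + intermediate → target (k = 0.00124 L mol⁻¹ s⁻¹)
    second nucleophile + intermediate → other capture product (k = 0.00259 L mol⁻¹ s⁻¹)
    crystals ⇌ target, rate k4*(cs4 - [target]) while solid is left; crystals form when [target] > cs4 (solubility = 0.500 M, k = 0.00122 s⁻¹)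
    second nucleophile → decomposed reagent (k = 2.89 × 10⁻⁵ s⁻¹)
    second nucleophile + target ⇌ idle adduct, settled at all times (K = 0.451 L mol⁻¹)

At 15.0 d this flask's second nucleophile stood at 0% of its own charge and decomposed reagent at 1.66 M. The capture yield leaves 1.6 points of share above this result; at 150 d the flask held 73.4% target and 26.6% other capture product.

On the neighbour with 0.77 M of second nucleophile, the capture yield gives a ceiling of 89.6%. That flask gave 85.4%, with 80.4% target and 13.8% other capture product, which is 17.2% of its own charge of second nucleophile, more than the capture yield of 12.9%.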